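## The problem

Target 19 is a single oxolane with three contiguous stereocentres. C2 bears a 3,4,5-trimethoxyphenyl group, C3 a hydroxymethyl group and C4 a 3-hydroxy-4,5-dimethoxybenzyl group, with C2/C3 trans and C3/C4 cis, (2R,3S,4S). No second ring holds these centres, so they must be set on an open chain or a temporary ring and carried over. The C3/C4 cis pair is the hard part: it is the less stable arrangement on the oxolane and cannot be corrected once the ring exists. C2 is benzylic and oxygen-bound, so it can be set last under control of C3, trans being preferred kinetically and thermodynamically. The same feature makes C2 fragile: strong acid ionizes C2–O1 and can send the cation into the neighbouring electron-rich benzyl ring (an aryltetralin), and forcing hydrogenolysis cleaves the bond. The phenol must be masked for any organometallic step and released without touching that bond. The enabling feature is that C3, C4, the hydroxymethyl carbon on C3 and ring carbon C5 form a four-carbon unit oxidized at both ends. It maps onto a butenolide with the hydroxymethyl carbon as carbonyl, C3 as α-carbon, C4 as β-carbon and C5 as an acetal carbon that can carry a chiral auxiliary; a trans-disubstituted lactone, the stable arrangement there, becomes the cis pair of 19 because the oxolane is later closed through different atoms.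

## Retrosynthesis

19 is traced to its benzyl ether 18. No skeletal bond is cut. The benzyl group keeps the phenol silent during the organolithium chemistry; a silyl ether was the neighbouring choice but is less secure towards n-BuLi and LiAlH4. The forward step must cleave the aryl O–CH2Ph bond and stop before the C2–O1 bond.

18 is cut at O1–C2, giving triol 16 by way of benzylic cation 17. The neighbouring cut, O1–C5, would require telling apart the two primary hydroxyls of the triol. The O1–C2 cut needs no differentiation, since only the C5 hydroxyl can reach the cation in a five-membered closure, and it makes the carbinol configuration irrelevant. The precursor is an open chain with only two stereocentres that matter. The forward reaction must ionize under conditions mild enough that oxygen capture beats arene capture.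

16 is the fully reduced form of lactone 15: the C–O bond to the auxiliary and the lactone C–O bond are re-formed, so that the CH2OH carbon becomes a carbonyl and C5 a menthyloxy acetal. 15 in turn comes from dithiane 14 by exchanging two C–H bonds of the benzylic CH2 for C–S bonds. Against carrying a benzyl group from the start, the dithiane gives the benzylic carbon nucleophilic character. The forward reactions are a desulfurization and a hydride reduction that also releases the auxiliary 7.

14 is cut at two C–C bonds: lactone C4–dithiane carbon (the future C4–CH2Ar bond) and lactone C3–carbinol carbon (the future C2–C3 bond). This gives lithiated dithiane precursor 3, chiral butenolide 9 and aldehyde 10. Cutting only the aldol bond would leave a chiral β-benzyl lactone to be made separately; cutting C3–C4 would put both hard centres into one less controllable event. The three pieces are achiral or auxiliary-based, and all three stereocentres of 14 derive from the acetal centre of 9. The forward reaction must add 1,4 and anti to the menthyloxy group, then trap the enolate anti to the new substituent.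

3 is the dithioacetal of aldehyde 2, the benzyl ether of commercial 1. 9 is the (+)-menthyl acetal of pseudo-acid 6, which comes from furfural 4 by oxidative loss of the formyl carbon. The only demand is that one acetal epimer be obtained pure, which crystallization with acid-mediated epimerization of epimer 8 delivers.

## Roads not taken

Alternative 1: The doubly protected target A1 is cut at the ring bond C3–C4 and at the CH2–aryl bond of the C4 arm, leading to bromo allyl ether A2 and aryl bromide A3. In the forward step a nickel catalyst from NiBr2(dme), 4,4'-di-tert-butyl-2,2'-bipyridine and Zn abstracts bromine from A2. The C3 radical closes 5-exo onto the O-allyl group, and the new primary radical is arylated by A3.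
- Merits: ring closure and a C–C coupling in one operation; C2 is preset, so no ionizing closure is needed; only two deprotections follow. In endgame length and in avoiding sulfur and strong hydride this road is better than the chosen one.
- Weak points: C3 and C4 are both set in one radical closure controlled only by C2. The chair-like transition state favours the required pattern, but such oxa-hexenyl closures are usually only moderately selective. Any two-electron organometallic at C3 (alkylzinc or alkylnickel) would expel the β-allyloxy or β-silyloxy group. A2 itself needs an enantio- and regiocontrolled synthesis of several steps.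
- Comparison: the chosen plan sets against the shorter endgame a strong auxiliary-controlled bias, a crystalline chiral building block and a stereo-array stored in its stable form.

Alternative 2: Cyclobutene A4 is cut across both new ring bonds, back to dihydrofuran A5 and arylalkyne A6. A cationic monovalent cobalt bisphosphine catalyst (from CoBr2, Zn and NaB[3,5-(CF3)2C6H3]4) would join the alkyne to the C3=C4 bond of A5 in a (2+2) cycloaddition anti to the C2 aryl group.
- Merits: the cis ring fusion guarantees the C3/C4 cis relation; the step is catalytic and needs no auxiliary. On these points it is better than the chosen plan.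
- Weak points: the regiochemistry (alkyne CH to C3, aryl-bearing carbon to C4) rests only on a steric preference. Terminal arylalkynes tend to oligomerize and 2,5-dihydrofurans to isomerize to enol ethers. Cleaving the cyclobutene double bond of A4 leaves a formyl group on C3 and an aroyl group on C4, so both centres become epimerizable α-carbonyl positions in their less stable cis form. The aryl ketone must then be deoxygenated next to the labile C2–O1 bond. A5 must be made enantioenriched.
- Comparison: the chosen plan holds the same pair as a trans lactone, where epimerization can only restore what is wanted, and needs fewer steps after the key event.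

Alternative 3: Furofuranone A7 is cut at C2–C3 and C4–C5 of the oxolane, back to aryl butenolide A8 and carbonyl ylide A10, released from chloro silylmethyl ether A9 by CsF.
- Merits: the oxolane is closed directly with C2 set in the cycloaddition rather than by a cation, and the lactone carbonyl already sits on C3. Hydrogenolysis of the lactone's benzylic C–O bond and reduction of the acid would finish the skeleton. For ring construction and C2 control this road is as good as or better than the chosen one.
- Weak points: regiochemistry and exo/endo selectivity of an unsymmetrical, non-stabilized ylide are uncertain. The γ-proton of A8 is benzylic and vinylogously acidic, so the stereocentre meant to steer the cycloaddition can racemize under basic fluoride. A8 needs its own asymmetric synthesis. Hydrogenolysis must distinguish two benzylic C–O bonds.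
- Comparison: the chosen plan sets against it a configurationally robust acetal centre in 9 and bond formations whose regiochemistry is fixed by polarity.

Key step: step 5

## Route

Assumption: 14 is drawn as the anti (S) carbinol epimer expected from a closed aldol transition state; any syn epimer formed alongside is carried unseparated through steps 6 and 7, because step 8 ionizes this centre and both epimers converge on 18.

In the names below, "d-menthyl" stands for (1S,2R,5S)-2-isopropyl-5-methylcyclohexyl.

Step 1
Reactants: 1 3-hydroxy-4,5-dimethoxybenzaldehyde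
Product: 2 3-(benzyloxy)-4,5-dimethoxybenzaldehyde
Conditions: BnBr (1.1 equiv), K2CO3, DMF, rt to 50 °C
Reagents that add atoms: benzyl bromide, BrCc1ccccc1
Why: Williamson etherification of the phenoxide; the benzyl ether masks the acidic phenol for the organolithium step 5 and is removable at the end by hydrogenolysis.

Step 2
Reactants: 2 3-(benzyloxy)-4,5-dimethoxybenzaldehyde
Product: 3 2-[3-(benzyloxy)-4,5-dimethoxyphenyl]-1,3-dithiane
Conditions: HS(CH2)3SH (1.1 equiv), BF3·OEt2 (0.2 equiv), CH2Cl2, 0 °C to rt
Reagents that add atoms: propane-1,3-dithiol, SCCCS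
Why: Lewis-acid-catalysed dithioacetalization of an aromatic aldehyde; it turns the formyl carbon into an acyl-anion equivalent whose two C–S bonds are later replaced by C–H, and a catalytic charge of BF3·OEt2 at 0 °C leaves the benzyl ether alone.

Step 3
Reactants: 4 furfural
Product: 6 5-hydroxyfuran-2(5H)-one (racemic), via furfural endoperoxide 5 (not isolated)
Conditions: O2, hν (visible), methylene blue (cat.), MeOH, 20 °C
Reagents that add atoms: dioxygen, O=O
Why: Dye-sensitized photooxygenation: singlet oxygen adds (4+2) across C2 and C5 of the furan to give endoperoxide 5, and methanol attacks the formyl group, expelling methyl formate and leaving pseudo-acid 6.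

Step 4
Reactants: 6 5-hydroxyfuran-2(5H)-one; 7 (+)-menthol
Product: 9 (5S)-5-(d-menthyloxy)furan-2(5H)-one, via 5R acetal epimer 8 (not isolated)
Conditions: 7 (1.0 equiv), camphor-10-sulfonic acid (cat.), PhMe, reflux with azeotropic removal of water; crystallization from hexanes; mother liquor re-equilibrated with the same acid and recrystallized
Reagents that add atoms: none
Why: Acid-catalysed acetalization of the lactol hydroxyl gives both C5 epimers, which interconvert through the ring oxocarbenium ion; the 5S epimer of the d-menthyl series is the crystalline one, so epimer 8 is drained into 9 and the acetal centre is obtained pure without chromatography.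

Step 5
Reactants: 3 2-[3-(benzyloxy)-4,5-dimethoxyphenyl]-1,3-dithiane; 9 (5S)-5-(d-menthyloxy)furan-2(5H)-one; 10 3,4,5-trimethoxybenzaldehyde
Product: 14 (3R,4S,5S)-4-{2-[3-(benzyloxy)-4,5-dimethoxyphenyl]-1,3-dithian-2-yl}-3-[(S)-hydroxy(3,4,5-trimethoxyphenyl)methyl]-5-(d-menthyloxy)dihydrofuran-2(3H)-one, via lithiated dithiane 11 (not isolated), via lactone lithium enolate 12 (not isolated), via lithium aldolate 13 (not isolated)
Conditions: 3 (1.05 equiv), n-BuLi (1.05 equiv), THF, −78 °C; then 9 (1.0 equiv), −78 °C; then 10 (1.2 equiv), −78 °C; AcOH quench at −78 °C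
Reagents that add atoms: none
Why: n-BuLi removes the C2 proton of 3 to give the sulfur-stabilized benzylic anion 11, which adds in Michael fashion to lactone C4 of 9, forming the future C4–CH2Ar bond and enolate 12. Enolate 12 is intercepted at lactone C3 by aldehyde 10 in an aldol addition (the future C2–C3 bond), and aldolate 13 is protonated cold with acetic acid before retro-aldol can set in. The closest known reaction type is the tandem conjugate addition and enolate trapping of 2-aryl-2-lithio-1,3-dithianes on 5-alkoxyfuran-2(5H)-ones, a standard entry to lignan skeletons. No ring is closed; two skeletal bonds and three stereocentres are created. The C5 menthyloxy group shields one face of the nearly flat butenolide, so the bulky anion enters anti to it and fixes lactone C4; the new dithianyl group then sends the aldehyde to the opposite face of the enolate, fixing lactone C3 trans to C4. The carbinol centre arises in a closed six-membered chair transition state on the ring-locked E-enolate with the aryl group equatorial, which should favour the anti (S) epimer; this centre is erased by ionization in step 8. The step needs 1,4- over 1,2-addition, secured by the soft, hindered aryl dithiane anion and the acetal-activated enoate, and clean C-aldol capture, secured by low temperature and a non-enolizable aldehyde.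

Step 6
Reactants: 14 (3R,4S,5S)-4-{2-[3-(benzyloxy)-4,5-dimethoxyphenyl]-1,3-dithian-2-yl}-3-[(S)-hydroxy(3,4,5-trimethoxyphenyl)methyl]-5-(d-menthyloxy)dihydrofuran-2(3H)-one
Product: 15 (3R,4S,5S)-4-[3-(benzyloxy)-4,5-dimethoxybenzyl]-3-[(S)-hydroxy(3,4,5-trimethoxyphenyl)methyl]-5-(d-menthyloxy)dihydrofuran-2(3H)-one
Conditions: Raney Ni (W-2, washed neutral, excess), EtOH–THF, rt
Reagents that add atoms: none
Why: Reductive desulfurization of a benzylic dithioacetal on hydrogen-loaded Raney nickel replaces both C–S bonds by C–H; at room temperature with neutral-washed nickel the lactone, the acetal, the aryl benzyl ether and the carbinol should survive, and the trans lactone is the stable arrangement, so no stereocentre is at risk.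

Step 7
Reactants: 15 (3R,4S,5S)-4-[3-(benzyloxy)-4,5-dimethoxybenzyl]-3-[(S)-hydroxy(3,4,5-trimethoxyphenyl)methyl]-5-(d-menthyloxy)dihydrofuran-2(3H)-one
Product: 16 (2S,3S)-2-[3-(benzyloxy)-4,5-dimethoxybenzyl]-3-[(S)-hydroxy(3,4,5-trimethoxyphenyl)methyl]butane-1,4-diol
Conditions: LiAlH4 (excess), THF, 0 °C to rt; H2O then aq. NaOH work-up
Reagents that add atoms: none
Why: Hydride reduction of the γ-alkoxy lactone (a cyclic acylal): the carbonyl carbon goes to CH2OH, the expelled hemiacetal alkoxide collapses to the C5 aldehyde with loss of menthoxide and is reduced in turn, so both ring carbons emerge as primary alcohols and auxiliary 7 is released for recovery; reduction outruns enolization, so the two backbone stereocentres are untouched.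

Step 8
Reactants: 16 (2S,3S)-2-[3-(benzyloxy)-4,5-dimethoxybenzyl]-3-[(S)-hydroxy(3,4,5-trimethoxyphenyl)methyl]butane-1,4-diol
Product: 18 [(2R,3S,4S)-4-[3-(benzyloxy)-4,5-dimethoxybenzyl]-2-(3,4,5-trimethoxyphenyl)oxolan-3-yl]methanol, via benzylic cation 17 (not isolated)
Conditions: camphor-10-sulfonic acid (10 mol%), CH2Cl2, 0 °C to rt, stopped at full conversion
Reagents that add atoms: none
Why: Acid-catalysed dehydrative etherification: the electron-rich benzylic carbinol ionizes to cation 17, which is captured in a five-membered closure by the C5 hydroxyl (the other primary hydroxyl could only form an oxetane); the aryl group settles trans to the C3 hydroxymethyl group both in the closing transition state and by reversible reopening, so either carbinol epimer gives the (2R) oxolane.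

Step 9
Reactants: 18 [(2R,3S,4S)-4-[3-(benzyloxy)-4,5-dimethoxybenzyl]-2-(3,4,5-trimethoxyphenyl)oxolan-3-yl]methanol
Product: 19 [(2R,3S,4S)-4-(3-hydroxy-4,5-dimethoxybenzyl)-2-(3,4,5-trimethoxyphenyl)oxolan-3-yl]methanol
Conditions: H2 (1 atm), 10% Pd/C, EtOAc, rt, stopped after uptake of one equivalent
Reagents that add atoms: none
Why: Hydrogenolysis of an aryl benzyl ether over palladium is much faster than cleavage of the dialkyl benzylic ether C2–O1 in a neutral, non-acidic solvent, so the phenol should be freed with the oxolane and all three stereocentres intact.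

## Compound list

1 | 3-hydroxy-4,5-dimethoxybenzaldehyde | COc1cc(C=O)cc(O)c1OC | starting material
2 | 3-(benzyloxy)-4,5-dimethoxybenzaldehyde | COc1cc(C=O)cc(OCc2ccccc2)c1OC | intermediate
3 | 2-[3-(benzyloxy)-4,5-dimethoxyphenyl]-1,3-dithiane | COc1cc(C2SCCCS2)cc(OCc3ccccc3)c1OC | intermediate
4 | furfural (furan-2-carbaldehyde) | O=Cc1ccco1 | starting material
5 | furfural endoperoxide, 2,3,7-trioxabicyclo[2.2.1]hept-5-ene-1-carbaldehyde (racemic) | O=CC12OOC(C=C1)O2 | intermediate (not isolated)
6 | 5-hydroxyfuran-2(5H)-one (racemic) | O=C1C=CC(O)O1 | intermediate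
7 | (+)-menthol, (1S,2R,5S)-2-isopropyl-5-methylcyclohexan-1-ol | CC(C)[C@H]1CC[C@H](C)C[C@@H]1O | starting material
8 | (5R)-5-{[(1S,2R,5S)-2-isopropyl-5-methylcyclohexyl]oxy}furan-2(5H)-one | O=C1O[C@@H](O[C@H]2C[C@@H](C)CC[C@@H]2C(C)C)C=C1 | intermediate (not isolated)
9 | (5S)-5-{[(1S,2R,5S)-2-isopropyl-5-methylcyclohexyl]oxy}furan-2(5H)-one | O=C1O[C@H](O[C@H]2C[C@@H](C)CC[C@@H]2C(C)C)C=C1 | intermediate
10 | 3,4,5-trimethoxybenzaldehyde | COc1cc(C=O)cc(OC)c1OC | starting material
11 | 2-[3-(benzyloxy)-4,5-dimethoxyphenyl]-2-lithio-1,3-dithiane | [Li]C1(c2cc(OC)c(OC)c(OCc3ccccc3)c2)SCCCS1 | intermediate (not isolated)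
12 | lithium enolate of (4S,5S)-4-{2-[3-(benzyloxy)-4,5-dimethoxyphenyl]-1,3-dithian-2-yl}-5-(d-menthyloxy)dihydrofuran-2(3H)-one | [Li]OC1=C[C@H](C2(c3cc(OC)c(OC)c(OCc4ccccc4)c3)SCCCS2)[C@@H](O[C@H]2C[C@@H](C)CC[C@@H]2C(C)C)O1 | intermediate (not isolated)
13 | lithium alkoxide of 14 | O=C1O[C@H](O[C@H]2C[C@@H](C)CC[C@@H]2C(C)C)[C@@H](C2(c3cc(OC)c(OC)c(OCc4ccccc4)c3)SCCCS2)[C@@H]1[C@H](O[Li])c1cc(OC)c(OC)c(OC)c1 | intermediate (not isolated)
14 | (3R,4S,5S)-4-{2-[3-(benzyloxy)-4,5-dimethoxyphenyl]-1,3-dithian-2-yl}-3-[(S)-hydroxy(3,4,5-trimethoxyphenyl)methyl]-5-{[(1S,2R,5S)-2-isopropyl-5-methylcyclohexyl]oxy}dihydrofuran-2(3H)-one | O=C1O[C@H](O[C@H]2C[C@@H](C)CC[C@@H]2C(C)C)[C@@H](C2(c3cc(OC)c(OC)c(OCc4ccccc4)c3)SCCCS2)[C@@H]1[C@H](O)c1cc(OC)c(OC)c(OC)c1 | intermediate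
15 | (3R,4S,5S)-4-[3-(benzyloxy)-4,5-dimethoxybenzyl]-3-[(S)-hydroxy(3,4,5-trimethoxyphenyl)methyl]-5-{[(1S,2R,5S)-2-isopropyl-5-methylcyclohexyl]oxy}dihydrofuran-2(3H)-one | O=C1O[C@H](O[C@H]2C[C@@H](C)CC[C@@H]2C(C)C)[C@@H](Cc2cc(OC)c(OC)c(OCc3ccccc3)c2)[C@@H]1[C@H](O)c1cc(OC)c(OC)c(OC)c1 | intermediate
16 | (2S,3S)-2-[3-(benzyloxy)-4,5-dimethoxybenzyl]-3-[(S)-hydroxy(3,4,5-trimethoxyphenyl)methyl]butane-1,4-diol | OC[C@@H](Cc1cc(OC)c(OC)c(OCc2ccccc2)c1)[C@@H](CO)[C@H](O)c1cc(OC)c(OC)c(OC)c1 | intermediate
17 | benzylic cation from 16, (2S,3S)-configured 1,4-dihydroxybutane carrying the (3,4,5-trimethoxyphenyl)methylium carbon on C3 | OC[C@@H](Cc1cc(OC)c(OC)c(OCc2ccccc2)c1)[C@@H](CO)[CH+]c1cc(OC)c(OC)c(OC)c1 | intermediate (not isolated)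
18 | [(2R,3S,4S)-4-[3-(benzyloxy)-4,5-dimethoxybenzyl]-2-(3,4,5-trimethoxyphenyl)oxolan-3-yl]methanol | COc1cc(C[C@@H]2CO[C@@H](c3cc(OC)c(OC)c(OC)c3)[C@@H]2CO)cc(OCc4ccccc4)c1OC | intermediate
19 | [(2R,3S,4S)-4-(3-hydroxy-4,5-dimethoxybenzyl)-2-(3,4,5-trimethoxyphenyl)oxolan-3-yl]methanol | COc1cc(C[C@@H]2CO[C@@H](c3cc(OC)c(OC)c(OC)c3)[C@@H]2CO)cc(O)c1OC | target

## Step count and risks

Total: 9 steps. Longest linear sequence: 7 steps (1, 2, 5, 6, 7, 8, 9 from compound 1; equally 3, 4, 5, 6, 7, 8, 9 from compound 4).

Step 5 (key step). The most likely failure is incomplete or reversible aldol capture. Enolate 12 is flanked by the quaternary dithiane carbon and the aldehyde is electron-rich, so addition may be slow, aldolate 13 may revert, or the enolate may be quenched by proton transfer, leaving only the Michael adduct. The fallback separates the two bond formations. It sets out from 3 and 9: the same conjugate addition, quenched with NH4Cl, should give (4S,5S)-4-{2-[3-(benzyloxy)-4,5-dimethoxyphenyl]-1,3-dithian-2-yl}-5-(d-menthyloxy)dihydrofuran-2(3H)-one F1. Raney Ni desulfurization of F1 should give the benzyl lactone (4S,5S)-4-[3-(benzyloxy)-4,5-dimethoxybenzyl]-5-(d-menthyloxy)dihydrofuran-2(3H)-one F2. Its less hindered enolate (LiN(iPr)2, THF, −78 °C) is then added to 10, anti to the benzyl group, and the route is rejoined at 15.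

Step 6. The most likely failure is loss of chemoselectivity on the nickel surface: base-induced retro-aldol cleavage of the β-hydroxy lactone, together with partial hydrogenolysis of the aryl benzyl ether. The fallback changes the order of events. It sets out from 14, which is first reduced with LiAlH4 to the dithianyl triol (2S,3S)-2-{2-[3-(benzyloxy)-4,5-dimethoxyphenyl]-1,3-dithian-2-yl}-3-[(S)-hydroxy(3,4,5-trimethoxyphenyl)methyl]butane-1,4-diol F3. F3 has no carbonyl group left for a retro-aldol; it is then desulfurized with Raney Ni, and the route is rejoined at 16. Loss of the benzyl ether could be repaired by selective O-benzylation of the phenol (BnBr, K2CO3).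

Step 8. The most likely failure is diversion of cation 17 away from oxygen capture. The benzyl ring is activated ortho and para by two oxygens and can alkylate irreversibly (Friedel–Crafts closure to an aryltetralin), and prolonged acid reopens 18 and gives that pathway repeated chances. The fallback activates the benzylic carbon as part of an acetoxonium ion instead of a free cation, by analogy with the orthoester-mediated cyclodehydration of 1,2,n-triols. It sets out from 16: MeC(OMe)3 and pyridinium p-toluenesulfonate should give the cyclic orthoester (2S)-3-[3-(benzyloxy)-4,5-dimethoxyphenyl]-2-[(4S,5S)-2-methoxy-2-methyl-4-(3,4,5-trimethoxyphenyl)-1,3-dioxan-5-yl]propan-1-ol F4. Catalytic BF3·OEt2 at low temperature ionizes the orthoester to a 1,3-dioxan-2-ylium ion, and the free C5 hydroxyl displaces its benzylic C–O bond in a five-membered closure. Inversion of the anti carbinol gives the (2R) configuration, in the form of [(2R,3S,4S)-4-[3-(benzyloxy)-4,5-dimethoxybenzyl]-2-(3,4,5-trimethoxyphenyl)oxolan-3-yl]methyl acetate F5. Methanolysis (K2CO3, MeOH) rejoins the route at 18.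

Step 9. The most likely failure is over-reduction: hydrogenolytic opening of the oxolane at the benzylic C2–O1 bond once the benzyl ether is gone. The fallback removes the benzyl group before the oxolane exists, since an open-chain benzylic alcohol is hydrogenolysed more slowly than a benzylic ether. It sets out from 16: H2 over Pd/C should give the phenolic triol (2S,3S)-2-(3-hydroxy-4,5-dimethoxybenzyl)-3-[(S)-hydroxy(3,4,5-trimethoxyphenyl)methyl]butane-1,4-diol F6. The acid closure of step 8 applied to F6 then gives 19 directly.

## Further compounds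

F1 | step 5 | (4S,5S)-4-{2-[3-(benzyloxy)-4,5-dimethoxyphenyl]-1,3-dithian-2-yl}-5-{[(1S,2R,5S)-2-isopropyl-5-methylcyclohexyl]oxy}dihydrofuran-2(3H)-one | O=C1C[C@H](C2(c3cc(OC)c(OC)c(OCc4ccccc4)c3)SCCCS2)[C@@H](O[C@H]2C[C@@H](C)CC[C@@H]2C(C)C)O1
F2 | step 5 | (4S,5S)-4-[3-(benzyloxy)-4,5-dimethoxybenzyl]-5-{[(1S,2R,5S)-2-isopropyl-5-methylcyclohexyl]oxy}dihydrofuran-2(3H)-one | O=C1C[C@H](Cc2cc(OC)c(OC)c(OCc3ccccc3)c2)[C@@H](O[C@H]2C[C@@H](C)CC[C@@H]2C(C)C)O1
F3 | step 6 | (2S,3S)-2-{2-[3-(benzyloxy)-4,5-dimethoxyphenyl]-1,3-dithian-2-yl}-3-[(S)-hydroxy(3,4,5-trimethoxyphenyl)methyl]butane-1,4-diol | OC[C@@H](C1(c2cc(OC)c(OC)c(OCc3ccccc3)c2)SCCCS1)[C@@H](CO)[C@H](O)c1cc(OC)c(OC)c(OC)c1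
F4 | step 8 | (2S)-3-[3-(benzyloxy)-4,5-dimethoxyphenyl]-2-[(4S,5S)-2-methoxy-2-methyl-4-(3,4,5-trimethoxyphenyl)-1,3-dioxan-5-yl]propan-1-ol (orthoester carbon epimers) | COC1(C)OC[C@H]([C@@H](CO)Cc2cc(OC)c(OC)c(OCc3ccccc3)c2)[C@@H](c2cc(OC)c(OC)c(OC)c2)O1
F5 | step 8 | [(2R,3S,4S)-4-[3-(benzyloxy)-4,5-dimethoxybenzyl]-2-(3,4,5-trimethoxyphenyl)oxolan-3-yl]methyl acetate | COc1cc(C[C@@H]2CO[C@@H](c3cc(OC)c(OC)c(OC)c3)[C@@H]2COC(C)=O)cc(OCc4ccccc4)c1OC
F6 | step 9 | (2S,3S)-2-(3-hydroxy-4,5-dimethoxybenzyl)-3-[(S)-hydroxy(3,4,5-trimethoxyphenyl)methyl]butane-1,4-diol | OC[C@@H](Cc1cc(OC)c(OC)c(O)c1)[C@@H](CO)[C@H](O)c1cc(OC)c(OC)c(OC)c1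
A1 | alternative 1 | tert-butyl{[(2R,3S,4S)-4-[3-(benzyloxy)-4,5-dimethoxybenzyl]-2-(3,4,5-trimethoxyphenyl)oxolan-3-yl]methoxy}dimethylsilane | COc1cc(C[C@@H]2CO[C@@H](c3cc(OC)c(OC)c(OC)c3)[C@@H]2CO[Si](C)(C)C(C)(C)C)cc(OCc4ccccc4)c1OC
A2 | alternative 1 | tert-butyl{[(3S)-2-bromo-3-(prop-2-en-1-yloxy)-3-(3,4,5-trimethoxyphenyl)propyl]oxy}dimethylsilane (bromide epimers) | C=CCO[C@@H](c1cc(OC)c(OC)c(OC)c1)C(Br)CO[Si](C)(C)C(C)(C)C
A3 | alternative 1 | 1-(benzyloxy)-5-bromo-2,3-dimethoxybenzene | COc1cc(Br)cc(OCc2ccccc2)c1OC
A4 | alternative 2 | cis-fused 6-[3-(benzyloxy)-4,5-dimethoxyphenyl]-2-(3,4,5-trimethoxyphenyl)-3-oxabicyclo[3.2.0]hept-6-ene, aryl at C2 on the face opposite the cyclobutene | COc1cc(C2=C[C@H]3[C@H](c4cc(OC)c(OC)c(OC)c4)OC[C@@H]23)cc(OCc5ccccc5)c1OC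
A5 | alternative 2 | (2R)-2-(3,4,5-trimethoxyphenyl)-2,5-dihydrofuran | COc1cc(cc(OC)c1OC)[C@@H]1OCC=C1
A6 | alternative 2 | 1-(benzyloxy)-5-ethynyl-2,3-dimethoxybenzene | COc1cc(C#C)cc(OCc2ccccc2)c1OC
A7 | alternative 3 | cis-fused 6-[3-(benzyloxy)-4,5-dimethoxyphenyl]-2-(3,4,5-trimethoxyphenyl)-3,7-dioxabicyclo[3.3.0]octan-8-one, both aryl groups exo | O=C1O[C@@H](c2cc(OC)c(OC)c(OCc3ccccc3)c2)[C@@H]2CO[C@@H](c3cc(OC)c(OC)c(OC)c3)[C@H]12
A8 | alternative 3 | (5R)-5-[3-(benzyloxy)-4,5-dimethoxyphenyl]furan-2(5H)-one | O=C1O[C@@H](c2cc(OC)c(OC)c(OCc3ccccc3)c2)C=C1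
A9 | alternative 3 | {[chloro(3,4,5-trimethoxyphenyl)methoxy]methyl}trimethylsilane | COc1cc(cc(OC)c1OC)C(Cl)OC[Si](C)(C)C
A10 | alternative 3 | carbonyl ylide of 3,4,5-trimethoxybenzaldehyde (O-methylide) | [CH2-][O+]=Cc1cc(OC)c(OC)c(OC)c1
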